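## The problem

Abruquinone B (17) is an isoflavan. A dihydropyran ring C (O1, C2, C3, C4, C4a, C8a) is fused to a tetraoxygenated benzene ring A (O1 on C8a, methoxy groups on C6, C7 and C8), and C3 carries, through C1', a 2,3-dimethoxy-1,4-benzoquinone as ring B. The skeleton is small, so the synthesis is decided by three questions: how the O1–C2 and C3–C4 bonds of ring C are made, how the single stereocentre C3 (S) is set, and when the quinone appears. C3 bears two methylene arms that differ only at their far ends (C2 ends on oxygen, C4 on ring A), and there is no second stereocentre to relay from, so its configuration must come from an auxiliary, a reagent or a catalyst. The quinone is the fragile group: it is electrophilic, reducible and base-sensitive, and the C3–H bond next to it can be lost by tautomerism, so it is best unveiled last from a phenol at C3' whose free para carbon C6' takes up the second oxygen. Ring A is itself an electron-rich tetraalkoxybenzene, so the final oxidant must recognise a free phenol only. The enabling feature is that O1 and C4 sit on neighbouring carbons of ring A. O1–C8a–C4a–C4 is therefore the skeleton of an ortho-quinone methide, an electron-poor 1-oxadiene, and C2–C3 is a two-carbon partner that can bring ring B on C3 and a donor oxygen on C2. Because C4 is a methylene, such a cycloaddition creates only C2 and C3 as stereocentres, and C2 is reduced to a methylene afterwards.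

## Retrosynthesis

**17 to 16.** No skeletal bond is cut; the C6' carbonyl oxygen is removed, giving phenol 16. A phenol is preferred over a hydroquinone dimethyl ether because an oxidative demethylation strong enough for ring B would also attack ring A. The forward step needs an oxidant that takes a phenol with a free para position to the para-quinone under near-neutral conditions.

**16 to 15 to 14.** The phenol is masked as benzyl ether 15, which survives base, organomagnesium reagents and Lewis acids and comes off by neutral hydrogenolysis. The C2 methylene of 15 is then traced to an acetal carbon: one C2–H bond is exchanged for the C2–O bond of a 2-alkoxychroman, 14. This raises C2 to the aldehyde oxidation level and gives it the donor oxygen that a cycloaddition partner needs. The forward reduction must cleave the exocyclic C2–O bond and leave C3 alone.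

**14 to 6 and 12 (through 13).** O1–C2 and C3–C4 are cut together, which opens ring C into ortho-quinone methide 13 and enol ether 12. Cutting only O1–C2 (an etherification) or only C3–C1' (an arylation) would leave the stereocentre to a separate step on an open chain or on a preformed chroman. The double cut makes both ring bonds, the ring and C3 in one event, with the regiochemistry fixed by polarity. 13 is not a storable compound; it is drawn from benzyl alcohol carbonate 6, which is achiral and three steps from a commercial phenol. 12 carries no stereocentre of its own, only those of a commercial auxiliary. The forward reaction must generate 13 cold enough for the auxiliary to discriminate the two faces of 12, and must keep the (E) geometry.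

**6 to 5 to 3 to 1.** The C4–C4a bond is traced to an ortho-formylation of 2,3,4-trimethoxyphenol 1, whose only free ortho position is the one required. Aldehyde 3 is protected on the phenolic oxygen with di-tert-butyl dicarbonate 4 to give 5, and the aldehyde is reduced to 6. The order matters: acylating before reducing avoids having to distinguish two hydroxyl groups. The reduction must not produce a free alkoxide, since that would start the carbonate transfer too early.

**12 to 10 and 11, then 10 to 9 to 8 to 7.** The vinyl C–O bond is cut to give (E)-alkenylboronate 10 and (1S,2R)-trans-2-phenylcyclohexanol 11. An alkoxymethylene Wittig reaction or the addition of the alcohol to an alkyne would give mixtures of geometric isomers, whereas a boronate made by syn-hydroboration is purely (E) and couples with retention. 10 comes from alkyne 9 and 9 from aldehyde 8 by one-carbon homologation. 8 is the benzyl ether of commercial 3-hydroxy-4,5-dimethoxybenzaldehyde 7, which already holds the full oxygen pattern of ring B.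

## Roads not taken

**Alternative 1: conjunctive coupling on a vinyl boronate.** The cut is C3–C1' and C4–C4a around a two-carbon vinyl unit. Arylboronate A1 and vinyllithium A2 form an ate complex. Under Pd(OAc)2 and a chiral MandyPhos ligand, ring A triflate A3 induces a 1,2-shift of the aryl group from boron to carbon while palladium delivers ring A to the terminal carbon, giving secondary boronate A4 with boron where C2 will be.
- Merits: C3 is set by a catalyst, with no auxiliary to attach, match and remove. Either enantiomer is available from the ligand, and three simple pieces are joined at once.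
- Weak points: no ring closes and C2 is missing. A4 needs a Matteson homologation at a hindered benzylic boron, oxidation, debenzylation and Mitsunobu closure before desilylation and quinone formation, about six steps after the key step against three here. A3 is very electron-rich and has an ortho benzyloxy group, so oxidative addition is slow and direct Suzuki-type aryl transfer from the ate complex can compete.
- Comparison: on control of C3 this road is in principle the better one. The chosen plan sets against it that its key step forms ring C with both ring bonds and C2 in place, and that the auxiliary is cleaved in the very step that corrects C2.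

**Alternative 2: photo-Wolff aryl shift with lactonising ketene capture.** The cut is C3–C1' (aryl migration) and O1–C2. Irradiation of α-diazoketone A5 expels N2 with migration of ring B. The ring A phenol captures the aryl(alkyl)ketene under a chiral amine such as O-acetylquinidine, closing ring C as dihydrocoumarin A6 with enantioselective protonation at C3.
- Merits: like the chosen plan it closes ring C in the key step. It needs no metal and no auxiliary, and the precursor is achiral.
- Weak points: C3 is created as the α-carbon of an aryl ester of an arylacetic acid, the most acidic position available, so the amine that sets it can also erase it. The tethered phenol can capture the ketene without the catalyst through an easy six-membered closure, which gives racemic material. The C2 carbonyl must then be removed by reduction to a diol and a second closure of ring C, with C3 staying next to a carbonyl until the reduction is complete. A5 also requires a diazo transfer next to a free phenol.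
- Comparison: ring-forming economy is equal and there is no stoichiometric auxiliary. The chosen plan sets against it that C3 in 14 sits beside an acetal carbon with no acidifying neighbour, and that three steps remain after the key step, not four or five.

**Alternative 3: Catellani annulation of ring A with a chiral bromo alcohol.** The cut is C4–C4a and O1–C8a, both bonds from ring A to ring C. Under Pd(OAc)2, a bulky biaryl phosphine, norbornene and Cs2CO3, iodide A7 is alkylated at its free ortho position by the primary bromide of A8. The tethered alkoxide then displaces palladium at the ipso carbon to give chroman A9, which is identical with 15.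
- Merits: the product needs no correction at C2 and joins the end game directly, one step shorter after the key step than the chosen plan. A7 is trivial, and its single ortho methoxy group is what mono-alkylation requires. The stereocentre arrives ready-made and is not a reacting centre.
- Weak points: the stereochemical problem is moved into a separate multistep enantioselective preparation of A8. A8 has a benzylic hydrogen β to bromine, so elimination under Cs2CO3 at the temperature of the annulation is likely. Its β-branched bromide is slow in the alkylation of the palladacycle. The C–O termination with a primary alkoxide must outrun β-hydride elimination from the palladium alkoxide.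
- Comparison: if the annulation worked, the end game would be shorter than here. The chosen plan sets against it that stereocentre and ring are made in the same step from achiral or commercial chiral material, and that this bond set has close precedent for quinone methides from this type of carbonate, including aryl-substituted enol ethers.

Key step: step 8

## Route

Assumption: the (1S,2R) enantiomer of trans-2-phenylcyclohexanol is taken to leave open the face of the enol ether that leads to (3S). If the cycloaddition shows the opposite sense, the equally available (1R,2S) enantiomer replaces it; only the auxiliary descriptors in 11, 12 and 14 then change.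

Step 1
Reactants: 1 2,3,4-trimethoxyphenol
Product: 3 2-hydroxy-3,4,5-trimethoxybenzaldehyde, via 6-(hydroxymethyl)-2,3,4-trimethoxyphenol 2 (not isolated)
Conditions: MgCl2, Et3N, (CH2O)n, MeCN, reflux; then aq. HCl
Reagents that add atoms: paraformaldehyde (reacting as formaldehyde), C=O
Why: Magnesium-mediated ortho-formylation of a phenol (Casnati–Skattebøl reaction): the magnesium phenolate delivers formaldehyde to the only free ortho carbon, and the magnesium salt of salicyl alcohol 2 is oxidised by a second formaldehyde through Oppenauer-type hydride transfer.

Step 2
Reactants: 3 2-hydroxy-3,4,5-trimethoxybenzaldehyde; 4 di-tert-butyl dicarbonate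
Product: 5 tert-butyl (2-formyl-4,5,6-trimethoxyphenyl) carbonate
Conditions: DMAP (cat.), i-Pr2NEt, THF, 0 °C to rt
Reagents that add atoms: none
Why: DMAP-catalysed O-acylation of a phenol by an anhydride; the aldehyde is inert and there is no second hydroxyl group to compete.

Step 3
Reactants: 5 tert-butyl (2-formyl-4,5,6-trimethoxyphenyl) carbonate
Product: 6 tert-butyl [2-(hydroxymethyl)-4,5,6-trimethoxyphenyl] carbonate
Conditions: BH3·THF, THF, 0 °C; then H2O
Reagents that add atoms: none
Why: Borane reduction of an aldehyde runs through a neutral alkoxyborane, so no free alkoxide arises that could pull the carbonate group across before step 8; aryl carbonates are inert to borane at this temperature.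

Step 4
Reactants: 7 3-hydroxy-4,5-dimethoxybenzaldehyde
Product: 8 3-(benzyloxy)-4,5-dimethoxybenzaldehyde
Conditions: BnBr, K2CO3, DMF, rt
Reagents that add atoms: benzyl bromide, BrCc1ccccc1
Why: Williamson ether synthesis on a phenoxide with a reactive benzylic halide; the aldehyde is not enolisable.

Step 5
Reactants: 8 3-(benzyloxy)-4,5-dimethoxybenzaldehyde
Product: 9 1-(benzyloxy)-5-ethynyl-2,3-dimethoxybenzene
Conditions: dimethyl (1-diazo-2-oxopropyl)phosphonate, K2CO3, MeOH, rt
Reagents that add atoms: dimethyl (1-diazo-2-oxopropyl)phosphonate, CC(=O)C(=[N+]=[N-])P(=O)(OC)OC
Why: Seyferth–Gilbert homologation in the Ohira–Bestmann variant: methanolysis frees the diazomethylphosphonate anion, which olefinates the aldehyde, and loss of N2 with 1,2-hydrogen shift gives the terminal alkyne; the mild carbonate base suits an aryl aldehyde with ether groups.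

Step 6
Reactants: 9 1-(benzyloxy)-5-ethynyl-2,3-dimethoxybenzene
Product: 10 2-{(E)-2-[3-(benzyloxy)-4,5-dimethoxyphenyl]ethenyl}-4,4,5,5-tetramethyl-1,3,2-dioxaborolane
Conditions: pinacolborane, Cp2Zr(H)Cl (cat.), Et3N (cat.), CH2Cl2, rt to 40 °C
Reagents that add atoms: pinacolborane, CC1(C)OBOC1(C)C
Why: Zirconium-catalysed hydroboration of a terminal arylalkyne; syn addition with boron on the terminal carbon gives the (E)-alkenylboronate only.

Step 7
Reactants: 10 2-{(E)-2-[3-(benzyloxy)-4,5-dimethoxyphenyl]ethenyl}-4,4,5,5-tetramethyl-1,3,2-dioxaborolane; 11 (1S,2R)-trans-2-phenylcyclohexan-1-ol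
Product: 12 1-(benzyloxy)-2,3-dimethoxy-5-[(E)-2-{[(1S,2R)-2-phenylcyclohexyl]oxy}ethenyl]benzene
Conditions: Cu(OAc)2 (2 equiv), Et3N (4 equiv), 11 (3 equiv, excess recovered), 4 Å MS, CH2Cl2, rt
Reagents that add atoms: none
Why: Chan–Lam-type oxidative C–O coupling of an alkenyl pinacolboronate with an aliphatic alcohol; transmetalation to divalent copper and reductive elimination from trivalent copper keep the (E) geometry, the alcohol C–O bond is not broken so the auxiliary stereocentres are untouched, and Et3N buffers the acetic acid so the enol ether survives.

Step 8
Reactants: 6 tert-butyl [2-(hydroxymethyl)-4,5,6-trimethoxyphenyl] carbonate; 12 1-(benzyloxy)-2,3-dimethoxy-5-[(E)-2-{[(1S,2R)-2-phenylcyclohexyl]oxy}ethenyl]benzene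
Product: 14 (2R,3S)-3-[3-(benzyloxy)-4,5-dimethoxyphenyl]-6,7,8-trimethoxy-2-{[(1S,2R)-2-phenylcyclohexyl]oxy}chroman (2,3-trans), via ortho-quinone methide 2,3,4-trimethoxy-6-methylidenecyclohexa-2,4-dien-1-one 13 (not isolated)
Conditions: t-BuMgCl (1.05 equiv on 6), 12 (1.5 equiv, excess recovered), toluene, −78 °C to rt; aq. NH4Cl
Reagents that add atoms: none
Why: t-BuMgCl deprotonates the benzylic alcohol of 6, the magnesium alkoxide takes the carbonate group over from the neighbouring phenolic oxygen, and the resulting phenoxide expels tert-butyl carbonate in a 1,4-elimination to give ortho-quinone methide 13 at low temperature. 13 is an electron-poor 1-oxadiene and 12 an electron-rich alkene, so they combine in an inverse-electron-demand hetero-Diels–Alder reaction; the closest known reaction type is the low-temperature cycloaddition of ortho-quinone methides from ortho-(tert-butoxycarbonyloxy)benzyl alcohols with enol ethers of chiral alcohols. Ring C is closed by an intermolecular [4+2] annulation in which C3–C4 and O1–C2 form in one concerted but asynchronous event, the carbon–carbon bond leading. The oxygen donor makes the aryl-bearing carbon of 12 the nucleophilic end, which bonds to the electrophilic methide carbon C4 while O1 closes on the alkoxy carbon, so the aryl group ends on C3 as an isoflavan requires. C3 is set by the auxiliary, whose phenyl ring lies over one face of the enol ether so that C4 adds to the open face. C2 is set relative to C3 by suprafacial addition to the (E) double bond, which gives the 2,3-trans relation; C4 is a methylene, so endo or exo approach leaves no further stereochemical trace. The step needs facial selectivity and capture of 13 by 12 faster than by itself: the first rests on the auxiliary and the low temperature that the anionic trigger allows, the second on forming 13 gradually in an excess of 12. A minor diastereomer should be separable because the auxiliary is still attached.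

Step 9
Reactants: 14 (2R,3S)-3-[3-(benzyloxy)-4,5-dimethoxyphenyl]-6,7,8-trimethoxy-2-{[(1S,2R)-2-phenylcyclohexyl]oxy}chroman
Product: 15 (3S)-3-[3-(benzyloxy)-4,5-dimethoxyphenyl]-6,7,8-trimethoxychroman
Conditions: Et3SiH (4 equiv), BF3·OEt2 (2 equiv), CH2Cl2, −78 to −30 °C; aq. NaHCO3
Reagents that add atoms: none
Why: Ionic hydrogenation of an acetal: BF3 binds the more basic alkyl oxygen, the auxiliary leaves as its alkoxide and the cyclic oxocarbenium ion takes hydride from Et3SiH at C2. C3 is not a reacting centre, and in the cold with excess silane hydride capture should outrun loss of the C3 proton, so (S) is carried through while C2 becomes a methylene.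

Step 10
Reactants: 15 (3S)-3-[3-(benzyloxy)-4,5-dimethoxyphenyl]-6,7,8-trimethoxychroman
Product: 16 2,3-dimethoxy-5-[(3S)-6,7,8-trimethoxychroman-3-yl]phenol
Conditions: H2 (1 atm), Pd/C, EtOAc–EtOH, rt
Reagents that add atoms: none
Why: Hydrogenolysis of a benzyl aryl ether over palladium on carbon; the remaining C–O bonds are aryl–O or non-benzylic alkyl–O bonds and are not cleaved, and C3 has no pathway for epimerisation under neutral conditions.

Step 11
Reactants: 16 2,3-dimethoxy-5-[(3S)-6,7,8-trimethoxychroman-3-yl]phenol
Product: 17 abruquinone B, 2,3-dimethoxy-5-[(3S)-6,7,8-trimethoxychroman-3-yl]cyclohexa-2,5-diene-1,4-dione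
Conditions: (KSO3)2NO (2.5 equiv), aq. KH2PO4, acetone–H2O, 0 °C to rt
Reagents that add atoms: potassium nitrosodisulfonate (KSO3)2NO, [K+].[K+].[O]N(S(=O)(=O)[O-])S(=O)(=O)[O-]
Why: Teuber oxidation of a phenol with a free para position: one equivalent of the nitroxyl radical removes the phenolic hydrogen and a second couples at C6' and delivers its oxygen, giving the para-quinone. Ring A has no free hydroxyl group and is not attacked, and the phosphate buffer keeps the medium near neutral so the C3–H next to the quinone is not ionised.

## Compound list

1 | 2,3,4-trimethoxyphenol | COc1ccc(O)c(OC)c1OC | starting material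
2 | 6-(hydroxymethyl)-2,3,4-trimethoxyphenol (formed as its magnesium phenolate) | COc1cc(CO)c(O)c(OC)c1OC | intermediate
3 | 2-hydroxy-3,4,5-trimethoxybenzaldehyde | COc1cc(C=O)c(O)c(OC)c1OC | intermediate
4 | di-tert-butyl dicarbonate | CC(C)(C)OC(=O)OC(=O)OC(C)(C)C | starting material
5 | tert-butyl (2-formyl-4,5,6-trimethoxyphenyl) carbonate | CC(C)(C)OC(=O)Oc1c(C=O)cc(OC)c(OC)c1OC | intermediate
6 | tert-butyl [2-(hydroxymethyl)-4,5,6-trimethoxyphenyl] carbonate | CC(C)(C)OC(=O)Oc1c(CO)cc(OC)c(OC)c1OC | intermediate
7 | 3-hydroxy-4,5-dimethoxybenzaldehyde | COc1cc(C=O)cc(O)c1OC | starting material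
8 | 3-(benzyloxy)-4,5-dimethoxybenzaldehyde | COc1cc(C=O)cc(OCc2ccccc2)c1OC | intermediate
9 | 1-(benzyloxy)-5-ethynyl-2,3-dimethoxybenzene | COc1cc(C#C)cc(OCc2ccccc2)c1OC | intermediate
10 | 2-{(E)-2-[3-(benzyloxy)-4,5-dimethoxyphenyl]ethenyl}-4,4,5,5-tetramethyl-1,3,2-dioxaborolane | COc1cc(/C=C/B2OC(C)(C)C(C)(C)O2)cc(OCc2ccccc2)c1OC | intermediate
11 | (1S,2R)-trans-2-phenylcyclohexan-1-ol | O[C@H]1CCCC[C@@H]1c1ccccc1 | starting material
12 | 1-(benzyloxy)-2,3-dimethoxy-5-[(E)-2-{[(1S,2R)-2-phenylcyclohexyl]oxy}ethenyl]benzene | COc1cc(/C=C/O[C@H]2CCCC[C@@H]2c2ccccc2)cc(OCc2ccccc2)c1OC | intermediate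
13 | 2,3,4-trimethoxy-6-methylidenecyclohexa-2,4-dien-1-one (ortho-quinone methide) | C=C1C=C(OC)C(OC)=C(OC)C1=O | intermediate
14 | (2R,3S)-3-[3-(benzyloxy)-4,5-dimethoxyphenyl]-6,7,8-trimethoxy-2-{[(1S,2R)-2-phenylcyclohexyl]oxy}chroman | COc1cc(cc(OCc2ccccc2)c1OC)[C@H]1[C@H](O[C@H]2CCCC[C@@H]2c2ccccc2)Oc2c(cc(OC)c(OC)c2OC)C1 | intermediate
15 | (3S)-3-[3-(benzyloxy)-4,5-dimethoxyphenyl]-6,7,8-trimethoxychroman | COc1cc(cc(OCc2ccccc2)c1OC)[C@H]1COc2c(cc(OC)c(OC)c2OC)C1 | intermediate
16 | 2,3-dimethoxy-5-[(3S)-6,7,8-trimethoxychroman-3-yl]phenol | COc1cc(cc(O)c1OC)[C@H]1COc2c(cc(OC)c(OC)c2OC)C1 | intermediate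
17 | abruquinone B, 2,3-dimethoxy-5-[(3S)-6,7,8-trimethoxychroman-3-yl]cyclohexa-2,5-diene-1,4-dione | COC1=C(OC)C(=O)C([C@H]2COc3c(cc(OC)c(OC)c3OC)C2)=CC1=O | target

## Step count and risks

Total: 11 steps. Longest linear sequence: 8 steps (steps 4 to 11, from 7); the ring A branch (steps 1 to 3) joins at step 8.

**Step 8 (key step).** The most likely failure is poor facial selectivity. A β-aryl enol ether is bulkier and less nucleophilic than the alkyl or unsubstituted vinyl ethers for which this auxiliary is established. In 13 the C7 methoxy group, para to the methide-bearing carbon, lowers the electrophilicity. The cycloaddition may therefore only proceed on warming, where the auxiliary discriminates less and self-condensation of 13 competes. The fallback keeps the cycloaddition as the ring-forming event and moves control of C3 to a catalyst. It sets out from 14 as whatever diastereomer mixture is obtained. Catalytic TsOH in hot toluene (or TMSOTf with i-Pr2NEt) should eliminate the auxiliary alcohol to give the achiral enol ether 3-[3-(benzyloxy)-4,5-dimethoxyphenyl]-6,7,8-trimethoxy-4H-chromene F1. Asymmetric hydrogenation of its C2=C3 bond with a cationic iridium phosphinooxazoline complex, [Ir(cod)(PHOX)]BArF, under H2 in CH2Cl2, a known reaction type for 4H- and 2H-chromenes, returns to the route at 15.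

**Step 7.** The oxidative coupling may stall because a hindered secondary alcohol is used in modest excess instead of as solvent. Protodeboronation and homocoupling of 10 would then consume the boronate, and the product can hydrolyse on acidic silica. The fallback changes the vinyl partner from a nucleophile to an electrophile. It sets out from 9: hydrozirconation with stoichiometric Cp2Zr(H)Cl followed by I2 should give 1-(benzyloxy)-5-[(E)-2-iodoethenyl]-2,3-dimethoxybenzene F2. Ullmann-type vinylation of 11 with CuI, 3,4,7,8-tetramethyl-1,10-phenanthroline and Cs2CO3 in toluene at 80 °C, which retains the geometry, returns at 12.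

**Step 9.** Two things can go wrong:
- Ionisation of the ring C–O bond, where the phenoxide is the better leaving group, would open ring C and give a phenol ether on reduction.
- Proton loss from C3 of the oxocarbenium ion would pass through the achiral 4H-chromene and erode the configuration.

The fallback replaces hydride capture by water capture, which gives the same product whichever C–O bond ionises. It sets out from 14: dilute aqueous HCl in THF at 0 °C should give the lactol (3S)-3-[3-(benzyloxy)-4,5-dimethoxyphenyl]-6,7,8-trimethoxychroman-2-ol F3 and free 11. Immediate reduction with NaBH4 in EtOH at 0 °C should give the diol (2S)-2-[3-(benzyloxy)-4,5-dimethoxyphenyl]-3-(2-hydroxy-3,4,5-trimethoxyphenyl)propan-1-ol F4. Mitsunobu closure (PPh3, diisopropyl azodicarboxylate, THF) at the primary carbon returns at 15. The open-chain aldehyde form of F3 is enolisable, so F3 is reduced without storage.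

**Step 11.** Oxygen transfer may be slow at C6', which is flanked by a methoxy group and the chromanyl group. Attack at the free ortho carbon C2' would then give the ortho-quinone, and the product quinone degrades if the medium turns basic. The fallback replaces the stoichiometric nitroxyl radical by a cobalt-catalysed oxygenation: 16 with Co(salen) under O2 in MeCN, a para-selective oxidation of phenols through a cobalt–superoxo species, goes directly to 17 and makes no new compound.

## Further compounds

F1 | step 8 | 3-[3-(benzyloxy)-4,5-dimethoxyphenyl]-6,7,8-trimethoxy-4H-chromene | COc1cc(cc(OCc2ccccc2)c1OC)C1=COc2c(cc(OC)c(OC)c2OC)C1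
F2 | step 7 | 1-(benzyloxy)-5-[(E)-2-iodoethenyl]-2,3-dimethoxybenzene | COc1cc(/C=C/I)cc(OCc2ccccc2)c1OC
F3 | step 9 | (3S)-3-[3-(benzyloxy)-4,5-dimethoxyphenyl]-6,7,8-trimethoxychroman-2-ol (both anomers) | COc1cc(cc(OCc2ccccc2)c1OC)[C@H]1C(O)Oc2c(cc(OC)c(OC)c2OC)C1
F4 | step 9 | (2S)-2-[3-(benzyloxy)-4,5-dimethoxyphenyl]-3-(2-hydroxy-3,4,5-trimethoxyphenyl)propan-1-ol | COc1cc(cc(OCc2ccccc2)c1OC)[C@@H](CO)Cc1cc(OC)c(OC)c(OC)c1O
F0 | step 11 | none | none
A1 | alternative 1 | 2-[3,4-dimethoxy-5-(triisopropylsilyloxy)phenyl]-4,4,5,5-tetramethyl-1,3,2-dioxaborolane | COc1cc(B2OC(C)(C)C(C)(C)O2)cc(O[Si](C(C)C)(C(C)C)C(C)C)c1OC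
A2 | alternative 1 | vinyllithium | [Li]C=C
A3 | alternative 1 | 2-(benzyloxy)-3,4,5-trimethoxyphenyl trifluoromethanesulfonate | COc1cc(OS(=O)(=O)C(F)(F)F)c(OCc2ccccc2)c(OC)c1OC
A4 | alternative 1 | pinacol (S)-2-[2-(benzyloxy)-3,4,5-trimethoxyphenyl]-1-[3,4-dimethoxy-5-(triisopropylsilyloxy)phenyl]ethylboronate | CC1(C)OB(OC1(C)C)[C@@H](Cc1cc(OC)c(OC)c(OC)c1OCc1ccccc1)c1cc(OC)c(OC)c(O[Si](C(C)C)(C(C)C)C(C)C)c1
A5 | alternative 2 | 2-diazo-1-[3,4-dimethoxy-5-(triisopropylsilyloxy)phenyl]-3-(2-hydroxy-3,4,5-trimethoxyphenyl)propan-1-one | COc1cc(cc(O[Si](C(C)C)(C(C)C)C(C)C)c1OC)C(=O)C(=[N+]=[N-])Cc1cc(OC)c(OC)c(OC)c1O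
A6 | alternative 2 | (S)-3-[3,4-dimethoxy-5-(triisopropylsilyloxy)phenyl]-6,7,8-trimethoxychroman-2-one | COc1cc(cc(O[Si](C(C)C)(C(C)C)C(C)C)c1OC)[C@H]1C(=O)Oc2c(cc(OC)c(OC)c2OC)C1
A7 | alternative 3 | 1-iodo-2,3,4-trimethoxybenzene | COc1ccc(I)c(OC)c1OC
A8 | alternative 3 | (S)-2-[3-(benzyloxy)-4,5-dimethoxyphenyl]-3-bromopropan-1-ol | COc1cc(cc(OCc2ccccc2)c1OC)[C@@H](CO)CBr
A9 | alternative 3 | (S)-3-[3-(benzyloxy)-4,5-dimethoxyphenyl]-6,7,8-trimethoxychroman (identical with 15) | COc1cc(cc(OCc2ccccc2)c1OC)[C@H]1COc2c(cc(OC)c(OC)c2OC)C1
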